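## Analysis of the target

Tricetin 3'-sulfate (12) is a flavone. A phloroglucinol-type ring A (free hydroxyls at C5 and C7) is fused through C4a/C8a to a 4-pyranone ring C (O1, C2, C3, C4, C4a, C8a), and C2 carries a pyrogallol-type ring B through the C2–C1' bond. There is no stereocentre; the only "relative" element is constitutional: ring B has local twofold symmetry (O3' and O5' equivalent, O4' unique), and the target breaks it by carrying the sulfate on O3' alone. Five phenolic oxygens are present and exactly one is sulfated, so the real selectivity problem is to tell O3' from O4'/O5' and from O5/O7. The aryl sulfate monoester is the sensitive group: it hydrolyses in acid, does not survive the Lewis acids that cleave methyl ethers, and turns every compound that carries it into an ion pair, so it must come late and be followed only by neutral hydrogenolysis. The free pyrogallol unit is air-sensitive in base, which rules out a basic last step. The feature the strategy uses is ring C itself: C4 is a lone carbonyl carbon between the arene carbon C4a and the alkene carbon C3, O1 sits on C8a ortho to C4a, and C2=C3 with its aryl group is at the oxidation level of an arylacetylene, so the six ring atoms map onto an ortho-iodophenol, carbon monoxide and an alkyne. A second feature is that a five-membered ketal can bridge only adjacent oxygens of ring B, so a bridge over O4'/O5' leaves exactly O3' free.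

## Retrosynthetic reasoning

12 ← 10 (through 11). Only protecting-group bonds are cut: the two benzyl C–O bonds at O5 and O7 and the two ketal C–O bonds at O4' and O5'. Hydrogenolysis is chosen because it leaves the S–O bonds alone, whereas acidic or Lewis-acidic deprotection would not. All protecting groups were chosen to fall in this one operation; protonation of the ion pair 11 then gives 12.

10 ← 9. The O3'–S bond is cut. Compound 9 has exactly one free hydroxyl, so the sulfation needs no selectivity of its own. The polar, acid-sensitive group is then carried through a single further step.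

9 ← 5 + 6 + 3 (key disconnection). Ring C is cut at three bonds at once: C4a–C4, C4–C3 and O1–C2. C4 becomes carbon monoxide 6, C2/C3 with ring B become the terminal alkyne 3, and O1/C8a/C4a with ring A become the ortho-iodophenol 5. The forward reaction must insert 6 between the aryl carbon of 5 and the alkyne carbon of 3 (giving ynone 7), then close the pyranone in the six-membered mode (through enaminone 8). This cut is preferred because neither half needs a preformed ketone, ester or acid chloride, the two halves are single arenes of similar size, and ring C forms under amine base only, which the ketal, the benzyl ethers and a free phenol tolerate.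

3 ← 2. The terminal alkyne carbon (later C3 of ring C) is cut off; the forward reaction is a one-carbon homologation of an aryl aldehyde to an arylacetylene with a diazophosphonate reagent under carbonate base.

2 ← 1. The two ketal C–O bonds are cut. The forward ketalisation is the step that differentiates ring B: only adjacent oxygens can be bridged, and the two possible bridges of 1 are equivalent, so a single compound with one free flanking hydroxyl (the later O3') results. The ketal is also hydrogenolysable, which fits the end game.

5 ← 4. The C–I bond ortho to the free hydroxyl is cut; the forward reaction is an ortho-selective electrophilic iodination of a phenol whose other two oxygens already carry the benzyl groups needed at O5 and O7.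

## Alternatives that were turned down

Alternative 1: The textbook cut of ring C at O1–C2 and C2–C3 (Baker–Venkataraman sequence). The ring A methyl ketone A1 would be O-acylated with the ring B acid chloride A2, base would shift the acyl group to carbon to give the 1,3-diketone A3, and hot acid would close ring C to the silyl ether A4, which is desilylated to 9. It was turned down for three reasons. Ring C costs four operations instead of one. An acid chloride cannot carry the free O3' hydroxyl, so a protecting group must be put on and taken off and the aldehyde level of 1 must be raised to the acid level. The cyclodehydration needs strong acid at heat, which endangers the ketal and the silyl ether in A3, the two groups that encode the differentiation of ring B.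

Alternative 2: Cut of the C2–C1' bond between ring C and ring B. The forward key step is an oxidative Heck-type coupling of chromone A5 with boronic acid A6 (divalent palladium catalyst, stoichiometric oxidant) to give 9. It was turned down because ring C must already exist in A5, which takes further steps from A1, so the key step makes one bond and the ring problem is only moved. A6 requires a halogenated pyrogallol precursor that the aldehyde series does not provide. Mechanistically, syn-carbopalladation of C2=C3 places palladium at C3 anti to the C2 hydrogen, so β-hydride elimination is not direct and protonation to the flavanone competes. The oxidant is also a poor match for the electron-rich free phenol of A6.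

Alternative 3: Construction of ring A from an open chain, cut at C4a–C5. The forward step is a biomimetic Claisen cyclisation of the pyranone keto ester A7, in which pyranone C3 attacks the ester carbonyl and enolisation gives the 5,7-dihydroxyflavone A8. It was turned down because it builds the one ring that can be bought with both oxygens already benzylated. A8 has free O5–H and O7–H beside O3'–H, so the differentiation is lost and must be restored by extra protection steps (O7–H, the most acidic, would sulfate first). A7 is a masked tetracarbonyl compound that needs multistep carbanion chemistry and can also close in an aldol mode.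

Key step: step 4

Assumption: the target is taken as the free hydrogen sulfate drawn in the SMILES; because aryl hydrogen sulfates hydrolyse under their own acidity, the group is carried as a triethylammonium salt and protonated only in the last operation, cold.

## Route

Step 1
Reactants: 1 3,4,5-trihydroxybenzaldehyde
Product: 2 7-hydroxy-2,2-diphenyl-1,3-benzodioxole-5-carbaldehyde
Conditions: Ph2CCl2 (1.2 equiv), Ph2O, 175 °C
Reagents that add atoms: dichlorodiphenylmethane, ClC(Cl)(c1ccccc1)c1ccccc1
Why: Thermal ketalisation of a catechol with a gem-dichloride; the five-membered 1,3-benzodioxole can bridge only two adjacent oxygens, and because O3 and O5 of 1 are equivalent either bridge gives the same compound 2 with one free flanking hydroxyl (the later O3').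

Step 2
Reactants: 2 7-hydroxy-2,2-diphenyl-1,3-benzodioxole-5-carbaldehyde
Product: 3 6-ethynyl-2,2-diphenyl-1,3-benzodioxol-4-ol
Conditions: Ohira–Bestmann reagent (1.5 equiv), K2CO3 (3.5 equiv), MeOH, 0 °C to rt; NH4Cl work-up
Reagents that add atoms: dimethyl (1-diazo-2-oxopropyl)phosphonate, CC(=O)C(=[N+]=[N-])P(=O)(OC)OC
Why: Seyferth–Gilbert homologation in the Ohira–Bestmann variant: methanolysis frees the diazomethylphosphonate anion, olefination and loss of N2 give an alkylidene carbene, and a 1,2-hydrogen shift gives the terminal alkyne. The phenoxide is meta to the aldehyde and cannot deactivate it by resonance, and the ketal is inert to carbonate.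

Step 3
Reactants: 4 3,5-bis(benzyloxy)phenol
Product: 5 3,5-bis(benzyloxy)-2-iodophenol
Conditions: NIS (1.0 equiv), CH2Cl2, −78 to −20 °C
Reagents that add atoms: N-iodosuccinimide, O=C1CCC(=O)N1I
Why: Electrophilic aromatic iodination; the two equivalent positions ortho to the free hydroxyl (C2/C6) are favoured statistically, are less hindered than C4 between two benzyloxy groups, and are reached by hydrogen-bond-guided delivery from the reagent in a non-polar solvent. One equivalent at low temperature should limit double iodination.

Step 4
Reactants: 5 3,5-bis(benzyloxy)-2-iodophenol; 3 6-ethynyl-2,2-diphenyl-1,3-benzodioxol-4-ol (1.2 equiv); 6 carbon monoxide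
Product: 9 5,7-bis(benzyloxy)-2-(7-hydroxy-2,2-diphenyl-1,3-benzodioxol-5-yl)-4H-chromen-4-one, via ynone 7 (not isolated), via enaminone 8 (not isolated)
Conditions: PdCl2(dppf) (5 mol %; dppf = 1,1'-bis(diphenylphosphino)ferrocene), CO (20 bar), Et2NH, 120 °C
Reagents that add atoms: diethylamine, CCNCC (its atoms are held only in intermediate 8 and leave again on ring closure)
Why: This is the palladium-catalysed carbonylative annulation of an ortho-iodophenol with a terminal arylacetylene and CO, a known three-component route to flavones. The divalent palladium precatalyst is reduced to zerovalent palladium, which inserts into the C–I bond of 5; CO 6 inserts to give an aroylpalladium species (C4a–C4), the amine-deprotonated alkyne 3 replaces iodide, and reductive elimination forms C4–C3 of ynone 7. Diethylamine then adds to the β-carbon of 7 to give enaminone 8, and the ortho-hydroxyl displaces the amine at that carbon by addition–elimination, forming O1–C2 and closing ring C in the six-membered (6-endo) mode. The selectivity needed is six-ring (flavone) against five-ring (aurone, 5-exo attack at the α-carbon) closure; the amine secures it, because in 8 only the amine-bearing carbon is electrophilic. The second selectivity is CO insertion before alkyne coupling (direct coupling would lead to a benzofuran); an electron-rich aryl group flanked by two ortho oxygens migrates to CO readily, and the CO pressure supports this. The free hydroxyl of 3 should be a spectator, since the amine solvent is the far more abundant competing nucleophile and acetylide capture of aroylpalladium is known to win even against it. The benzyl ethers and the ketal meet only amine base, and no stereocentre is formed.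

Step 5
Reactants: 9 5,7-bis(benzyloxy)-2-(7-hydroxy-2,2-diphenyl-1,3-benzodioxol-5-yl)-4H-chromen-4-one
Product: 10 triethylammonium 6-[5,7-bis(benzyloxy)-4-oxo-4H-chromen-2-yl]-2,2-diphenyl-1,3-benzodioxol-4-yl sulfate
Conditions: SO3·NEt3 (4 equiv), Et3N (2 equiv), DMF, 50 °C; silica, CH2Cl2/MeOH/Et3N
Reagents that add atoms: sulfur trioxide–triethylamine complex, CC[N+](CC)(CC)S(=O)(=O)[O-]
Why: O-Sulfation of a phenol with a sulfur trioxide–amine complex; 9 has a single free hydroxyl (O5/O7 benzylated, O4'/O5' in the ketal), so no regiochemical choice arises. The amine of the reagent becomes the counter-ion of a lipophilic, base-stable ion pair that should be chromatographable.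

Step 6
Reactants: 10 triethylammonium 6-[5,7-bis(benzyloxy)-4-oxo-4H-chromen-2-yl]-2,2-diphenyl-1,3-benzodioxol-4-yl sulfate
Product: 12 tricetin 3'-sulfate (5-(5,7-dihydroxy-4-oxo-4H-chromen-2-yl)-2,3-dihydroxyphenyl hydrogen sulfate), via triethylammonium salt 11 (not isolated)
Conditions: H2 (1 atm), Pd(OH)2/C, THF/MeOH, Et3N (trace), rt; filter; then sulfonic acid cation-exchange resin (H+ form), MeOH/H2O, 0 °C; freeze-dry
Reagents that add atoms: none
Why: Catalytic hydrogenolysis cleaves the two benzyl ethers and the doubly benzylic ketal C–O bonds in one operation; the sulfate monoester anion is inert to it, and the conjugated C2=C3 bond of a flavone is normally not reduced under these conditions. Cold cation exchange then converts ion pair 11 into the acid form 12, which is dried at once to limit acid-catalysed loss of the sulfate.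

## Compound list

1 | 3,4,5-trihydroxybenzaldehyde | O=Cc1cc(O)c(O)c(O)c1 | starting material
2 | 7-hydroxy-2,2-diphenyl-1,3-benzodioxole-5-carbaldehyde | O=Cc1cc(O)c2OC(c3ccccc3)(c3ccccc3)Oc2c1 | intermediate
3 | 6-ethynyl-2,2-diphenyl-1,3-benzodioxol-4-ol | C#Cc1cc(O)c2OC(c3ccccc3)(c3ccccc3)Oc2c1 | intermediate
4 | 3,5-bis(benzyloxy)phenol | Oc1cc(OCc2ccccc2)cc(OCc2ccccc2)c1 | starting material
5 | 3,5-bis(benzyloxy)-2-iodophenol | Oc1cc(OCc2ccccc2)cc(OCc2ccccc2)c1I | intermediate
6 | carbon monoxide | [C-]#[O+] | starting material
7 | 1-[2,4-bis(benzyloxy)-6-hydroxyphenyl]-3-(7-hydroxy-2,2-diphenyl-1,3-benzodioxol-5-yl)prop-2-yn-1-one | O=C(C#Cc1cc(O)c2OC(c3ccccc3)(c3ccccc3)Oc2c1)c1c(O)cc(OCc2ccccc2)cc1OCc1ccccc1 | intermediate (not isolated)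
8 | (E)-1-[2,4-bis(benzyloxy)-6-hydroxyphenyl]-3-(diethylamino)-3-(7-hydroxy-2,2-diphenyl-1,3-benzodioxol-5-yl)prop-2-en-1-one (drawn as E; the geometry has no consequence for the ring closure) | O=C(/C=C(/N(CC)CC)c1cc(O)c2OC(c3ccccc3)(c3ccccc3)Oc2c1)c1c(O)cc(OCc2ccccc2)cc1OCc1ccccc1 | intermediate (not isolated)
9 | 5,7-bis(benzyloxy)-2-(7-hydroxy-2,2-diphenyl-1,3-benzodioxol-5-yl)-4H-chromen-4-one | O=c1cc(-c2cc(O)c3OC(c4ccccc4)(c4ccccc4)Oc3c2)oc2cc(OCc3ccccc3)cc(OCc3ccccc3)c12 | intermediate
10 | triethylammonium 6-[5,7-bis(benzyloxy)-4-oxo-4H-chromen-2-yl]-2,2-diphenyl-1,3-benzodioxol-4-yl sulfate | O=c1cc(-c2cc(OS(=O)(=O)[O-])c3OC(c4ccccc4)(c4ccccc4)Oc3c2)oc2cc(OCc3ccccc3)cc(OCc3ccccc3)c12.CC[NH+](CC)CC | intermediate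
11 | triethylammonium 5-(5,7-dihydroxy-4-oxo-4H-chromen-2-yl)-2,3-dihydroxyphenyl sulfate | O=c1cc(-c2cc(O)c(O)c(OS(=O)(=O)[O-])c2)oc2cc(O)cc(O)c12.CC[NH+](CC)CC | intermediate (not isolated)
12 | tricetin 3'-sulfate, 5-(5,7-dihydroxy-4-oxo-4H-chromen-2-yl)-2,3-dihydroxyphenyl hydrogen sulfate | O=c1cc(-c2cc(O)c(O)c(OS(=O)(=O)O)c2)oc2cc(O)cc(O)c12 | target

## Step count and least certain steps

Total step count: 6. Longest linear sequence: 5 steps (steps 1, 2, 4, 5, 6, from 1 to 12); step 3 is the one-step side branch to 5.

Step 4 (key step). The most likely failure is capture of the aroylpalladium intermediate by the amine solvent (aminocarbonylation) or by a phenoxide, or hydrodeiodination, outrunning the alkyne coupling, because the aryl iodide is electron-rich and flanked by two ortho oxygens. A second failure is coupling without CO insertion, which leads towards a benzofuran. The fallback uses known chemistry that closes ring C at other bonds (O1–C2 and C2–C3). It sets out from aldehyde 2, which is condensed with the bought ketone A1 in a Claisen–Schmidt reaction (KOH, EtOH, rt) to give the chalcone (E)-1-[2,4-bis(benzyloxy)-6-hydroxyphenyl]-3-(7-hydroxy-2,2-diphenyl-1,3-benzodioxol-5-yl)prop-2-en-1-one F1. Oxidative cyclisation of F1 with catalytic I2 in DMSO at 120 °C (oxa-Michael closure, α-iodination, loss of HI, reoxidation of iodide by the solvent) should give flavone 9, where the fallback comes back to the route. Steps 2 and 3 are then not needed.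

Step 3. The most likely failure is poor ortho/para selectivity, that is iodination at C4 between the two benzyloxy groups, together with double iodination, since all three free ring positions are activated by three oxygens. The fallback replaces electrophilic substitution by directed ortho-metalation. It sets out from phenol 4, which is converted (MOMCl, i-Pr2NEt, CH2Cl2) into 1,3-bis(benzyloxy)-5-(methoxymethoxy)benzene F2. Lithiation with n-BuLi in THF at −20 °C occurs at the position flanked by the chelating methoxymethoxy group, and an I2 quench gives 1,5-bis(benzyloxy)-2-iodo-3-(methoxymethoxy)benzene F3. Acetal cleavage (HCl, MeOH, 40 °C) returns to the route at iodophenol 5.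

Step 5. The most likely failure is incomplete O-sulfation, or loss of the sulfate by hydrolysis while the ion pair is purified on silica. The fallback introduces the sulfate as a protected, neutral diester. It sets out from 9, which with 2,2,2-trichloroethyl chlorosulfate (Et3N, DMAP, THF) gives 6-[5,7-bis(benzyloxy)-4-oxo-4H-chromen-2-yl]-2,2-diphenyl-1,3-benzodioxol-4-yl 2,2,2-trichloroethyl sulfate F4, which can be chromatographed like any neutral compound. Reductive cleavage (Zn, HCO2NH4, MeOH, rt) gives ammonium 6-[5,7-bis(benzyloxy)-4-oxo-4H-chromen-2-yl]-2,2-diphenyl-1,3-benzodioxol-4-yl sulfate F5. Co-evaporation of F5 with Et3N in MeOH exchanges the cation and comes back to the route at 10.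

Step 2. The most likely failure is sluggish olefination of the aldehyde while it carries a phenoxide, leading to incomplete conversion and decomposition of the diazo reagent. The fallback is the Corey–Fuchs sequence. It sets out from aldehyde 2, which with CBr4 and PPh3 (CH2Cl2, 0 °C) gives 6-(2,2-dibromoethenyl)-2,2-diphenyl-1,3-benzodioxol-4-ol F6. Treatment of F6 with n-BuLi (3.2 equiv, THF, −78 °C; NH4Cl) causes bromine–lithium exchange, rearrangement to the lithium acetylide and protonation, and comes back to the route at alkyne 3.

## Further compounds

F1 | step 4 | (E)-1-[2,4-bis(benzyloxy)-6-hydroxyphenyl]-3-(7-hydroxy-2,2-diphenyl-1,3-benzodioxol-5-yl)prop-2-en-1-one | O=C(/C=C/c1cc(O)c2OC(c3ccccc3)(c3ccccc3)Oc2c1)c1c(O)cc(OCc2ccccc2)cc1OCc1ccccc1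
F2 | step 3 | 1,3-bis(benzyloxy)-5-(methoxymethoxy)benzene | COCOc1cc(OCc2ccccc2)cc(OCc2ccccc2)c1
F3 | step 3 | 1,5-bis(benzyloxy)-2-iodo-3-(methoxymethoxy)benzene | COCOc1cc(OCc2ccccc2)cc(OCc2ccccc2)c1I
F4 | step 5 | 6-[5,7-bis(benzyloxy)-4-oxo-4H-chromen-2-yl]-2,2-diphenyl-1,3-benzodioxol-4-yl 2,2,2-trichloroethyl sulfate | O=c1cc(-c2cc(OS(=O)(=O)OCC(Cl)(Cl)Cl)c3OC(c4ccccc4)(c4ccccc4)Oc3c2)oc2cc(OCc3ccccc3)cc(OCc3ccccc3)c12
F5 | step 5 | ammonium 6-[5,7-bis(benzyloxy)-4-oxo-4H-chromen-2-yl]-2,2-diphenyl-1,3-benzodioxol-4-yl sulfate | O=c1cc(-c2cc(OS(=O)(=O)[O-])c3OC(c4ccccc4)(c4ccccc4)Oc3c2)oc2cc(OCc3ccccc3)cc(OCc3ccccc3)c12.[NH4+]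
F6 | step 2 | 6-(2,2-dibromoethenyl)-2,2-diphenyl-1,3-benzodioxol-4-ol | BrC(Br)=Cc1cc(O)c2OC(c3ccccc3)(c3ccccc3)Oc2c1
A1 | alternative 1 | 1-[2,4-bis(benzyloxy)-6-hydroxyphenyl]ethanone | CC(=O)c1c(O)cc(OCc2ccccc2)cc1OCc1ccccc1
A2 | alternative 1 | 2,2-diphenyl-7-[(triisopropylsilyl)oxy]-1,3-benzodioxole-5-carbonyl chloride | O=C(Cl)c1cc(O[Si](C(C)C)(C(C)C)C(C)C)c2OC(c3ccccc3)(c3ccccc3)Oc2c1
A3 | alternative 1 | 1-[2,4-bis(benzyloxy)-6-hydroxyphenyl]-3-{2,2-diphenyl-7-[(triisopropylsilyl)oxy]-1,3-benzodioxol-5-yl}propane-1,3-dione | O=C(CC(=O)c1cc(O[Si](C(C)C)(C(C)C)C(C)C)c2OC(c3ccccc3)(c3ccccc3)Oc2c1)c1c(O)cc(OCc2ccccc2)cc1OCc1ccccc1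
A4 | alternative 1 | 5,7-bis(benzyloxy)-2-{2,2-diphenyl-7-[(triisopropylsilyl)oxy]-1,3-benzodioxol-5-yl}-4H-chromen-4-one | O=c1cc(-c2cc(O[Si](C(C)C)(C(C)C)C(C)C)c3OC(c4ccccc4)(c4ccccc4)Oc3c2)oc2cc(OCc3ccccc3)cc(OCc3ccccc3)c12
A5 | alternative 2 | 5,7-bis(benzyloxy)-4H-chromen-4-one | O=c1ccoc2cc(OCc3ccccc3)cc(OCc3ccccc3)c12
A6 | alternative 2 | (7-hydroxy-2,2-diphenyl-1,3-benzodioxol-5-yl)boronic acid | OB(O)c1cc(O)c2OC(c3ccccc3)(c3ccccc3)Oc2c1
A7 | alternative 3 | methyl 4-[6-(7-hydroxy-2,2-diphenyl-1,3-benzodioxol-5-yl)-4-oxo-4H-pyran-2-yl]-3-oxobutanoate | COC(=O)CC(=O)Cc1cc(=O)cc(-c2cc(O)c3OC(c4ccccc4)(c4ccccc4)Oc3c2)o1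
A8 | alternative 3 | 5,7-dihydroxy-2-(7-hydroxy-2,2-diphenyl-1,3-benzodioxol-5-yl)-4H-chromen-4-one | O=c1cc(-c2cc(O)c3OC(c4ccccc4)(c4ccccc4)Oc3c2)oc2cc(O)cc(O)c12
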